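## The problem

Atom labels used throughout: C1 = CH(OAc), C2 = CH(OBz), C3=C4 = alkene, C5 = epoxide CH, C6 = quaternary epoxide carbon, C7 = CH2O on C6. Plain numerals are compound numbers.

The target is a cyclohexene with a cis-fused oxirane across C5–C6, four contiguous stereocentres (C1, C2, C5 and quaternary C6) and three esters of two kinds: acetate on O1, benzoates on O2 and O7. O1 and O2 are trans. The oxirane oxygen is syn to O2 across C1 and anti to O1. C2 can therefore steer C6 through a 1,3-tether, whereas C1 can act only by shielding; C5 follows from C6 because the oxirane must be cis-fused. The vinyl epoxide opens at the allylic carbon under acid, and under base it can migrate (Payne shift) as soon as O1 or O7 is a free alkoxide; esters on neighbouring oxygens migrate under the same conditions. Every dienyl precursor with an allylic oxygen is one elimination away from a benzene ring. The acyl pattern demands that O1 and O2, two secondary allylic oxygens, be told apart. The feature that makes the key step possible is that O2 is homoallylic to C5=C6 inside the six-membered ring. When O2 is axial, a carbonate on it lies directly over C6 and can close a six-membered ring onto C6 only from the face the oxirane must occupy.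

## Retrosynthesis

**16 to 14 (through 15).** The acetate C–O bond on O1 and the benzoate C–O bond on O7 are cut last. An ester on O1 cannot be present earlier: it would attack the iodonium ion itself and it would not survive carbonate methanolysis. An O7 benzoate installed before the key step would be a second internal nucleophile next to C6 and would have to be put on twice. The forward reaction must acylate a primary hydroxyl before a secondary one that is wedged between C6 and C2.

**14 to 13 to 12.** The two silyl ethers (O1, O7) and the O2 benzoate are removed in thought. In 12 O2 is the only free hydroxyl, so its benzoylation needs no selectivity. The desilylation must avoid alkoxide formation next to the oxirane.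

**12 to 11.** The C5–O bond of the oxirane is cut. Iodocarbonate 11 carries iodine on C5 anti to the C6–O bond, so methanolysis of the carbonate releases a C6 alkoxide that closes the ring by backside displacement. The step is stereospecific.

**11 to 10 (key disconnection).** The C6–O bond is cut and its oxygen is returned to the carbonyl of a tert-butyl carbonate on O2 of diene 10. Peracid epoxidation of a dienyl triester was the neighbouring option; it would have to choose between two alkenes and between a face screened by O2 and a face screened by O1. A metal-catalysed epoxidation directed by a free O2 hydroxyl would strike the allylic C3=C4 alkene first. The tether removes the facial choice from the reagent. The precursor loses two stereocentres and the oxirane and keeps only the trans C1/C2 pair. The forward step must deliver the carbonate oxygen to C6 and not to C4.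

**10 to 9 to 8 to 7.** The carbonate and the O7 silyl ether are removed and the C7 carbinol is traced to a methyl ester. O7 is silylated, not benzoylated, because a silyl ether cannot act as a nucleophile and leaves C5=C6 more electron-rich. Reduction of 7 must also free O2, which it does because the O2 acetate of 7 is cleaved by the same hydride.

**7 to racemic 6.** The enantiomers are separated by lipase acylation of the one free carbinol. A catalytic asymmetric entry was weighed: inverse-demand cycloaddition of a pyran-2-one ester with an enediol bis-silyl ether and loss of CO2. It was set aside for two reasons. It needs the E enediol ether, whereas enolisation of an α-silyloxy aldehyde is expected to favour Z. It also delivers O1 and O2 as twins that must be differentiated afterwards. The price of the resolution is half of the material at an early, cheap stage.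

**6 to 5 to 4.** The C2–O bond is cut. O2 is introduced as an oxirane on the isolated C2=C3 alkene of 4, anti to the O1 silyl ether, and is revealed by a vinylogous E1cB opening (C4–H removed, C3–O broken). This secures the trans relation and gives O1 silylated and O2 free in one operation.

**4 to 2 + 3, and 2 to 1.** The C1–C6 and C4–C5 bonds are cut in a Diels–Alder sense. Silyl dienol ether 2 (from crotonaldehyde 1) and methyl propiolate 3 are both commercial-grade feedstocks. The forward reaction must give the adduct with the silyloxy carbon next to the ester carbon, without loss of silanol.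

## Roads not taken

**Alternative 1: spiro-epoxide moved into the ring by Payne rearrangement.** The cut is the C5–O oxirane bond, traced to spiro-epoxide A2 (oxirane between C6 and C7, free hydroxyl on C5 trans to the spiro C6–O bond, O2 as 4-methoxybenzyl ether). In the forward step, base turns the C5 hydroxyl into an alkoxide that attacks C6 with inversion and gives ring epoxide A1 with O7 as a free primary alcohol.
- Merits: the step is stereospecific, and the equilibrium should favour the more substituted oxirane and the primary alkoxide. O7 and O2 emerge already differentiated, which is better than the chosen plan, where step 12 must discriminate O7 from O1. No halogen electrophile meets a diene.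
- Weak points: the configuration of C6 in A2 has to be set beforehand, by methylene transfer to a ketone flanked by two oxygenated carbons or by epoxidation of an exocyclic alkene. A C5 hydroxyl would direct a metal-catalysed epoxidation to the syn face, which is the wrong arrangement. In A1 the free O1 alkoxide is trans to the new oxirane and can shift it once more toward C1.
- Comparison: both plans close the oxirane by intramolecular displacement. The chosen plan takes the configuration of C6 from C2, which is already secured; this road takes it from a spiro centre that needs its own control. Step counts would be similar.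

**Alternative 2: allylic sulfonium ylide closes carbocycle and oxirane together.** The cuts are C5–C6 and C5–O, leading to acyclic keto sulfonium salt A4. In the forward step a base such as KOt-Bu forms the C5 ylide, which adds to the C6 ketone and expels dimethyl sulfide to give tris-silyl epoxy cyclohexene A3.
- Merits: ring and oxirane form in one step. C1 and C2 come from an acyclic threo diol of the chiral pool, so no resolution is needed; in this respect it is better than the chosen plan. No aromatisation-prone dihydroarene appears before the key step.
- Weak points: two stereocentres arise in one addition whose facial bias at the α-silyloxy ketone is not secure. An ylide formed on an S-methyl group would undergo [2,3]-sigmatropic rearrangement. The ketone can enolise toward C1, with epimerisation or β-elimination. A3 carries two similar secondary silyl ethers, so placing acetate on O1 and benzoate on O2 needs a differentiation the chosen route has from step 3 onward.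
- Comparison: the chosen plan sets against the shorter skeleton assembly a tether-enforced C6 configuration and built-in O1/O2 differentiation.

**Alternative 3: furan Diels–Alder whose oxygen bridge becomes the oxirane.** The cuts are C1–C6 and C2–C3. Furfuryl benzoate A6 and 2-bromoacrolein A7 combine under a chiral oxazaborolidine-type boron Lewis acid to give 7-oxanorbornene bromo-aldehyde A5.
- Merits: absolute configuration comes from a catalyst. The carbocycle, C7 and the quaternary C6–O bond are made in one step from two simple achiral compounds. On enantiocontrol and early convergence this road is clearly better than the chosen plan, which discards half of 6 in step 4.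
- Weak points: furan cycloadditions are reversible and the regiochemistry with a 2-substituted furan is not assured. In A5, C1 carries bromine and a formyl group that must be excised and replaced by a carbinol of defined configuration. C2 is an unfunctionalised CH2. The bridging oxygen joins C6 to C3 and not to C5, so an allylic transposition of that oxygen is required. Each of these repairs is a multi-step task with its own stereochemical question.
- Comparison: the chosen plan sets against it that all four oxygens sit on the right carbons with the right relative configuration after three steps, and that the C6 face is fixed by a tether.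

Key step: step 8

Assumption: the lipase in step 4 is taken to acetylate the (5R) carbinol of 6, the sense usually found when the larger flank of a secondary alcohol also has CIP precedence. If the opposite holds, the recovered alcohol is the (5R,6R) enantiomer and enters step 5 in place of 7.

## Route

Step 1
Reactants: 1 (E)-but-2-enal (crotonaldehyde)
Product: 2 (E)-(buta-1,3-dien-1-yloxy)(tert-butyl)dimethylsilane
Conditions: TBSOTf, Et3N, Et2O, 0 °C → rt
Reagents that add atoms: tert-butyldimethylsilyl trifluoromethanesulfonate, CC(C)(C)[Si](C)(C)OS(=O)(=O)C(F)(F)F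
Why: Soft enolisation of the enal with γ-deprotonation is the standard preparation of silyl dienol ethers; the E isomer should dominate and any Z isomer is inert in the next step.

Step 2
Reactants: 2 (E)-(buta-1,3-dien-1-yloxy)(tert-butyl)dimethylsilane; 3 methyl prop-2-ynoate (methyl propiolate)
Product: 4 methyl 6-[(tert-butyldimethylsilyl)oxy]cyclohexa-1,4-diene-1-carboxylate (racemic)
Conditions: PhMe, BHT (cat.), 80 °C, sealed vessel
Reagents that add atoms: none
Why: Thermal Diels–Alder reaction of a 1-oxygenated diene with an alkynoate; the donor terminus of 2 bonds to the β-carbon of 3, so the silyloxy carbon ends next to the ester carbon. Neutral conditions should keep the doubly allylic silyl ether from eliminating.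

Step 3
Reactants: 4 methyl 6-[(tert-butyldimethylsilyl)oxy]cyclohexa-1,4-diene-1-carboxylate
Product: 6 methyl rac-(5R,6R)-6-[(tert-butyldimethylsilyl)oxy]-5-hydroxycyclohexa-1,3-diene-1-carboxylate, via racemic epoxy enoate 5 (not isolated)
Conditions: DMDO, acetone, −20 °C; evaporate; then DBU, CH2Cl2, 0 °C → rt
Reagents that add atoms: dimethyldioxirane, CC1(C)OO1
Why: The neutral dioxirane should epoxidise the isolated electron-rich C2=C3 alkene, not the enoate, and approach anti to the adjacent silyloxy group. DBU then removes the γ-proton on C4 and the dienolate opens the oxirane (vinylogous E1cB), leaving the new hydroxyl on C2 trans to the O1 silyl ether and the two oxygens differentiated.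

Step 4
Reactants: 6 methyl rac-(5R,6R)-6-[(tert-butyldimethylsilyl)oxy]-5-hydroxycyclohexa-1,3-diene-1-carboxylate
Product: 7 methyl (5R,6R)-5-(acetyloxy)-6-[(tert-butyldimethylsilyl)oxy]cyclohexa-1,3-diene-1-carboxylate
Conditions: Amano lipase PS, vinyl acetate, t-BuOMe, 30 °C, to about half conversion; chromatography
Reagents that add atoms: vinyl acetate, C=COC(C)=O
Why: Lipase-catalysed transesterification is a standard kinetic resolution of secondary carbinols with one large and one small flank; the acetate is separated from the unreacted (5S,6S) alcohol, which fixes the absolute configuration of C1 and C2 of the target.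

Step 5
Reactants: 7 methyl (5R,6R)-5-(acetyloxy)-6-[(tert-butyldimethylsilyl)oxy]cyclohexa-1,3-diene-1-carboxylate
Product: 8 (1R,6R)-6-[(tert-butyldimethylsilyl)oxy]-5-(hydroxymethyl)cyclohexa-2,4-dien-1-ol
Conditions: i-Bu2AlH (DIBAL-H, excess), CH2Cl2, −78 → −20 °C; aq. KNaC4H4O6
Reagents that add atoms: none
Why: The aluminium hydride reduces the dienoate 1,2 to the primary allylic alcohol and cleaves the acetate in the same operation; no stereocentre is touched and the work-up is non-acidic.

Step 6
Reactants: 8 (1R,6R)-6-[(tert-butyldimethylsilyl)oxy]-5-(hydroxymethyl)cyclohexa-2,4-dien-1-ol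
Product: 9 (1R,6R)-6-[(tert-butyldimethylsilyl)oxy]-5-{[(tert-butyldimethylsilyl)oxy]methyl}cyclohexa-2,4-dien-1-ol
Conditions: TBSCl (1.05 equiv), imidazole, CH2Cl2, −20 → 0 °C
Reagents that add atoms: tert-butyldimethylsilyl chloride, CC(C)(C)[Si](C)(C)Cl
Why: Selective silylation of a primary hydroxyl beside a hindered secondary one. A silyl ether on O7 cannot attack an iodonium ion and withdraws less electron density from C5=C6 than an ester would.

Step 7
Reactants: 9 (1R,6R)-6-[(tert-butyldimethylsilyl)oxy]-5-{[(tert-butyldimethylsilyl)oxy]methyl}cyclohexa-2,4-dien-1-ol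
Product: 10 tert-butyl (1R,6R)-6-[(tert-butyldimethylsilyl)oxy]-5-{[(tert-butyldimethylsilyl)oxy]methyl}cyclohexa-2,4-dien-1-yl carbonate
Conditions: Boc2O, DMAP (0.2 equiv), MeCN, rt
Reagents that add atoms: di-tert-butyl dicarbonate, CC(C)(C)OC(=O)OC(=O)OC(C)(C)C
Why: DMAP-catalysed carbonate formation on the only free hydroxyl places the tether on O2 without any regiochemical question.

Step 8
Reactants: 10 tert-butyl (1R,6R)-6-[(tert-butyldimethylsilyl)oxy]-5-{[(tert-butyldimethylsilyl)oxy]methyl}cyclohexa-2,4-dien-1-yl carbonate
Product: 11 (1R,5R,8R,9S)-8-iodo-9-[(tert-butyldimethylsilyl)oxy]-1-{[(tert-butyldimethylsilyl)oxy]methyl}-2,4-dioxabicyclo[3.3.1]non-6-en-3-one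
Conditions: IBr, PhMe, −78 °C; aq. Na2S2O3/NaHCO3
Reagents that add atoms: iodine monobromide, BrI
Why: IBr transfers I+ reversibly to the diene; the carbonyl oxygen of the carbonate, held on the upper face by C2, captures the cation at tertiary C6, and the dioxanylium ion loses its tert-butyl group as tert-butyl bromide, which makes the step irreversible. The closest known reaction is the iodocarbonate cyclisation of homoallylic tert-butyl carbonates with IBr at low temperature; its use on a conjugated ring diene is an extension of substrate, not of reaction type. The ring closed is the six-membered cyclic carbonate (6-exo), bridging C2 and C6 as a 2,4-dioxabicyclo[3.3.1]nonene; this needs the diaxial conformer of the trans C1/C2 dioxy unit, which allylic strain between the C6 substituent and an equatorial O1 silyl ether should favour. C6 is set by the tether, since the carbonate can reach it only on the face of O2; C5 is set by anti addition, iodine entering opposite the new C–O bond. The step needs attack at C6 and not at C4: C5=C6 is the more substituted alkene with only silyl ether neighbours, C3=C4 is deactivated by the allylic carbonate, and positive charge in an iodo-allyl cation concentrates on tertiary C6. If iodine enters at C3 instead (1,4-addition), the same C6–O bond forms and step 9 closes the same oxirane by SN2' displacement. The silyl ethers on O1 and O7 cannot compete as nucleophiles, as an ester at either position could.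

Step 9
Reactants: 11 (1R,5R,8R,9S)-8-iodo-9-[(tert-butyldimethylsilyl)oxy]-1-{[(tert-butyldimethylsilyl)oxy]methyl}-2,4-dioxabicyclo[3.3.1]non-6-en-3-one
Product: 12 (1S,2S,3R,6S)-2-[(tert-butyldimethylsilyl)oxy]-1-{[(tert-butyldimethylsilyl)oxy]methyl}-7-oxabicyclo[4.1.0]hept-4-en-3-ol
Conditions: K2CO3, MeOH, 0 °C → rt
Reagents that add atoms: none
Why: Methanolysis of the cyclic carbonate frees the C6 alkoxide, which displaces the anti iodide on C5 with inversion, the standard conversion of iodocarbonates into syn epoxy alcohols. O1 and O7 remain silylated, so no alkoxide adjacent to the oxirane can form and epoxide migration is excluded.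

Step 10
Reactants: 12 (1S,2S,3R,6S)-2-[(tert-butyldimethylsilyl)oxy]-1-{[(tert-butyldimethylsilyl)oxy]methyl}-7-oxabicyclo[4.1.0]hept-4-en-3-ol
Product: 13 (1S,2S,3R,6S)-2-[(tert-butyldimethylsilyl)oxy]-1-{[(tert-butyldimethylsilyl)oxy]methyl}-7-oxabicyclo[4.1.0]hept-4-en-3-yl benzoate
Conditions: BzCl, pyridine, DMAP (cat.), CH2Cl2, 0 °C
Reagents that add atoms: benzoyl chloride, O=C(Cl)c1ccccc1
Why: Routine acylation of the only free (allylic, secondary) hydroxyl under amine-buffered conditions that a vinyl epoxide tolerates.

Step 11
Reactants: 13 (1S,2S,3R,6S)-2-[(tert-butyldimethylsilyl)oxy]-1-{[(tert-butyldimethylsilyl)oxy]methyl}-7-oxabicyclo[4.1.0]hept-4-en-3-yl benzoate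
Product: 14 (1R,2S,3R,6S)-2-hydroxy-1-(hydroxymethyl)-7-oxabicyclo[4.1.0]hept-4-en-3-yl benzoate
Conditions: Bu4NF, AcOH (1:1), THF, 0 °C → rt
Reagents that add atoms: none
Why: Fluoride cleaves both silyl ethers. The acetic acid buffer prevents alkoxide formation, which would otherwise allow Payne migration of the oxirane toward O1 or O7 and benzoyl migration from O2 to O1. The change of descriptor at C1 of the bicycle is only a change of CIP ranking.

Step 12
Reactants: 14 (1R,2S,3R,6S)-2-hydroxy-1-(hydroxymethyl)-7-oxabicyclo[4.1.0]hept-4-en-3-yl benzoate
Product: 16 [(1S,2S,3R,6S)-2-(acetyloxy)-3-(benzoyloxy)-7-oxabicyclo[4.1.0]hept-4-en-1-yl]methyl benzoate, via hydroxy dibenzoate 15 (not isolated)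
Conditions: BzCl (1.05 equiv), 2,4,6-collidine, CH2Cl2, −40 → 0 °C; then Ac2O, DMAP (cat.), 0 °C → rt
Reagents that add atoms: benzoyl chloride, O=C(Cl)c1ccccc1; acetic anhydride, CC(=O)OC(C)=O
Why: The primary hydroxyl should be acylated far faster than the secondary one wedged between quaternary C6 and C2, so one equivalent of benzoyl chloride at low temperature should give the O7 benzoate. Acetic anhydride with DMAP then esterifies O1 in the same flask, and no stereocentre is involved.

## Compound list

1 | (E)-but-2-enal (crotonaldehyde) | C/C=C/C=O | starting material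
2 | (E)-(buta-1,3-dien-1-yloxy)(tert-butyl)dimethylsilane | C=C/C=C/O[Si](C)(C)C(C)(C)C | intermediate
3 | methyl prop-2-ynoate (methyl propiolate) | C#CC(=O)OC | starting material
4 | methyl 6-[(tert-butyldimethylsilyl)oxy]cyclohexa-1,4-diene-1-carboxylate, racemic (the 6S enantiomer, which leads to 16, is drawn) | COC(=O)C1=CCC=C[C@@H]1O[Si](C)(C)C(C)(C)C | intermediate
5 | methyl rac-(1R,2R,6R)-2-[(tert-butyldimethylsilyl)oxy]-7-oxabicyclo[4.1.0]hept-3-ene-3-carboxylate (oxirane trans to the silyloxy group) | COC(=O)C1=CC[C@H]2O[C@H]2[C@@H]1O[Si](C)(C)C(C)(C)C | intermediate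
6 | methyl rac-(5R,6R)-6-[(tert-butyldimethylsilyl)oxy]-5-hydroxycyclohexa-1,3-diene-1-carboxylate (trans, racemic) | O[C@@H]1C=CC=C(C(=O)OC)[C@H]1O[Si](C)(C)C(C)(C)C | intermediate
7 | methyl (5R,6R)-5-(acetyloxy)-6-[(tert-butyldimethylsilyl)oxy]cyclohexa-1,3-diene-1-carboxylate | CC(=O)O[C@@H]1C=CC=C(C(=O)OC)[C@H]1O[Si](C)(C)C(C)(C)C | intermediate
8 | (1R,6R)-6-[(tert-butyldimethylsilyl)oxy]-5-(hydroxymethyl)cyclohexa-2,4-dien-1-ol | O[C@@H]1C=CC=C(CO)[C@H]1O[Si](C)(C)C(C)(C)C | intermediate
9 | (1R,6R)-6-[(tert-butyldimethylsilyl)oxy]-5-{[(tert-butyldimethylsilyl)oxy]methyl}cyclohexa-2,4-dien-1-ol | O[C@@H]1C=CC=C(CO[Si](C)(C)C(C)(C)C)[C@H]1O[Si](C)(C)C(C)(C)C | intermediate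
10 | tert-butyl (1R,6R)-6-[(tert-butyldimethylsilyl)oxy]-5-{[(tert-butyldimethylsilyl)oxy]methyl}cyclohexa-2,4-dien-1-yl carbonate | CC(C)(C)OC(=O)O[C@@H]1C=CC=C(CO[Si](C)(C)C(C)(C)C)[C@H]1O[Si](C)(C)C(C)(C)C | intermediate
11 | (1R,5R,8R,9S)-8-iodo-9-[(tert-butyldimethylsilyl)oxy]-1-{[(tert-butyldimethylsilyl)oxy]methyl}-2,4-dioxabicyclo[3.3.1]non-6-en-3-one | O=C1O[C@@H]2C=C[C@@H](I)[C@](CO[Si](C)(C)C(C)(C)C)(O1)[C@H]2O[Si](C)(C)C(C)(C)C | intermediate
12 | (1S,2S,3R,6S)-2-[(tert-butyldimethylsilyl)oxy]-1-{[(tert-butyldimethylsilyl)oxy]methyl}-7-oxabicyclo[4.1.0]hept-4-en-3-ol | CC(C)(C)[Si](C)(C)O[C@H]1[C@H](O)C=C[C@@H]2O[C@@]21CO[Si](C)(C)C(C)(C)C | intermediate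
13 | (1S,2S,3R,6S)-2-[(tert-butyldimethylsilyl)oxy]-1-{[(tert-butyldimethylsilyl)oxy]methyl}-7-oxabicyclo[4.1.0]hept-4-en-3-yl benzoate | CC(C)(C)[Si](C)(C)O[C@H]1[C@H](OC(=O)c2ccccc2)C=C[C@@H]2O[C@@]21CO[Si](C)(C)C(C)(C)C | intermediate
14 | (1R,2S,3R,6S)-2-hydroxy-1-(hydroxymethyl)-7-oxabicyclo[4.1.0]hept-4-en-3-yl benzoate | O[C@H]1[C@H](OC(=O)c2ccccc2)C=C[C@@H]2O[C@@]21CO | intermediate
15 | [(1R,2S,3R,6S)-3-(benzoyloxy)-2-hydroxy-7-oxabicyclo[4.1.0]hept-4-en-1-yl]methyl benzoate | O[C@H]1[C@H](OC(=O)c2ccccc2)C=C[C@@H]2O[C@@]21COC(=O)c1ccccc1 | intermediate
16 | [(1S,2S,3R,6S)-2-(acetyloxy)-3-(benzoyloxy)-7-oxabicyclo[4.1.0]hept-4-en-1-yl]methyl benzoate | CC(=O)O[C@H]1[C@H](OC(=O)c2ccccc2)C=C[C@@H]2O[C@@]21COC(=O)c1ccccc1 | target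

## Step count and least certain steps

Total: 12 steps. Longest linear sequence: 12 steps, from crotonaldehyde 1.

**Step 8 (key step).** What may go wrong is capture of the iodine-bearing cation by the carbonate at C4 instead of C6. The tethered oxygen is equally close to both 1,3-related carbons, and iodine reaches the lower face of C5=C6 only past the axial O1 silyl ether. Plain iodobromination of the diene is a second possibility. Fallback, using steric instead of tether control: from 9, benzoylation of O2 (BzCl, pyridine) gives dienyl benzoate F1. Its trisubstituted C5=C6 alkene is epoxidised with dimethyldioxirane from the face opposite the adjacent O1 silyl ether. This returns to the route at 13.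

**Step 2.** What may go wrong is loss of silanol from the doubly allylic silyl ether during or after the cycloaddition, which aromatises the adduct to methyl benzoate. Fallback, with an alkene in place of the alkyne: from 2, cycloaddition with methyl (E)-3-bromoacrylate gives racemic bromo ester F2, whose silyl ether is only singly allylic. Dimethyldioxirane gives its epoxide F3. DBU (two equivalents) first expels HBr to form the enoate and then opens the oxirane as in step 3. This returns to the route at 6.

**Step 4.** What may go wrong is poor discrimination of the enantiomers by the enzyme, because the carbinol sits next to a bulky silyloxy group, or very slow acylation. Fallback, by classical separation of diastereomers: from 6, esterification with (S)-O-methylmandelic acid (DCC, DMAP) gives the (5R,6R) mandelate F4 and its (5S,6S) diastereomer F5, separable by chromatography. F4 is reduced with i-Bu2AlH exactly as 7, which cleaves the auxiliary and returns to the route at 8.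

**Step 12.** What may go wrong is incomplete discrimination between the primary and the hindered secondary hydroxyl, so that O1 is benzoylated in part. Fallback, by sequential deprotection instead of selective acylation: from 13, HF·pyridine buffered with excess pyridine at 0 °C removes only the primary silyl ether and gives hydroxy benzoate F6. Benzoylation gives dibenzoate silyl ether F7. Bu4NF buffered with AcOH then frees O1 and returns to the route at 15, which is acetylated as in the second stage of step 12.

## Further compounds

F1 | step 8 | (1R,6R)-6-[(tert-butyldimethylsilyl)oxy]-5-{[(tert-butyldimethylsilyl)oxy]methyl}cyclohexa-2,4-dien-1-yl benzoate | O=C(O[C@@H]1C=CC=C(CO[Si](C)(C)C(C)(C)C)[C@H]1O[Si](C)(C)C(C)(C)C)c1ccccc1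
F2 | step 2 | methyl 6-bromo-2-[(tert-butyldimethylsilyl)oxy]cyclohex-3-ene-1-carboxylate, racemic (ester cis to silyloxy, bromine trans to ester) | COC(=O)[C@@H]1[C@@H](Br)CC=C[C@@H]1O[Si](C)(C)C(C)(C)C
F3 | step 2 | methyl 4-bromo-2-[(tert-butyldimethylsilyl)oxy]-7-oxabicyclo[4.1.0]heptane-3-carboxylate, racemic (oxirane trans to silyloxy) | COC(=O)[C@@H]1[C@@H](Br)C[C@H]2O[C@H]2[C@@H]1O[Si](C)(C)C(C)(C)C
F4 | step 4 | methyl (5R,6R)-6-[(tert-butyldimethylsilyl)oxy]-5-{[(2S)-2-methoxy-2-phenylacetyl]oxy}cyclohexa-1,3-diene-1-carboxylate | CO[C@@H](c1ccccc1)C(=O)O[C@@H]1C=CC=C(C(=O)OC)[C@H]1O[Si](C)(C)C(C)(C)C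
F5 | step 4 | methyl (5S,6S)-6-[(tert-butyldimethylsilyl)oxy]-5-{[(2S)-2-methoxy-2-phenylacetyl]oxy}cyclohexa-1,3-diene-1-carboxylate | CO[C@@H](c1ccccc1)C(=O)O[C@H]1C=CC=C(C(=O)OC)[C@@H]1O[Si](C)(C)C(C)(C)C
F6 | step 12 | (1S,2S,3R,6S)-2-[(tert-butyldimethylsilyl)oxy]-1-(hydroxymethyl)-7-oxabicyclo[4.1.0]hept-4-en-3-yl benzoate | CC(C)(C)[Si](C)(C)O[C@H]1[C@H](OC(=O)c2ccccc2)C=C[C@@H]2O[C@@]21CO
F7 | step 12 | [(1S,2S,3R,6S)-3-(benzoyloxy)-2-[(tert-butyldimethylsilyl)oxy]-7-oxabicyclo[4.1.0]hept-4-en-1-yl]methyl benzoate | CC(C)(C)[Si](C)(C)O[C@H]1[C@H](OC(=O)c2ccccc2)C=C[C@@H]2O[C@@]21COC(=O)c1ccccc1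
A1 | alternative 1 | 1-(hydroxymethyl)-3-[(4-methoxybenzyl)oxy]-7-oxabicyclo[4.1.0]hept-4-en-2-ol, ring epoxide with the configuration of the target | O[C@H]1[C@H](OCc2ccc(OC)cc2)C=C[C@@H]2O[C@@]21CO
A2 | alternative 1 | 7-[(4-methoxybenzyl)oxy]-1-oxaspiro[2.5]oct-5-ene-4,8-diol, spiro C–O bond trans to the C5 hydroxyl | O[C@H]1[C@H](OCc2ccc(OC)cc2)C=C[C@H](O)[C@]13CO3
A3 | alternative 2 | 2,3-bis[(tert-butyldimethylsilyl)oxy]-1-{[(tert-butyldimethylsilyl)oxy]methyl}-7-oxabicyclo[4.1.0]hept-4-ene with the configuration of the target | CC(C)(C)[Si](C)(C)O[C@H]1[C@H](O[Si](C)(C)C(C)(C)C)C=C[C@@H]2O[C@@]21CO[Si](C)(C)C(C)(C)C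
A4 | alternative 2 | dimethyl{(2Z,4R,5S)-4,5,7-tris[(tert-butyldimethylsilyl)oxy]-6-oxohept-2-en-1-yl}sulfonium tetrafluoroborate | C[S+](C)C/C=C\[C@@H](O[Si](C)(C)C(C)(C)C)[C@H](O[Si](C)(C)C(C)(C)C)C(=O)CO[Si](C)(C)C(C)(C)C.F[B-](F)(F)F
A5 | alternative 3 | (2-bromo-2-formyl-7-oxabicyclo[2.2.1]hept-5-en-1-yl)methyl benzoate, formyl exo | O=C[C@]1(Br)C[C@H]2C=C[C@]1(COC(=O)c1ccccc1)O2
A6 | alternative 3 | furan-2-ylmethyl benzoate (furfuryl benzoate) | O=C(OCc1ccco1)c1ccccc1
A7 | alternative 3 | 2-bromoprop-2-enal (2-bromoacrolein) | C=C(Br)C=O
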